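**Plan**

1. Numbering used throughout (germacranolide style): ten-membered ring C1–C10 (C3 ketone, C4 methyl, C6 senecioate, C9 =CH, C10 carbinol); butenolide O–C8, C7=C11, C12 = lactone C=O, C13 = CH2OAc.
2. Retrosynthesis: after removing the C13 acetate, the ten-membered ring is undone by re-joining C3 to C8. The ketone C3 lies 1,6 to C8, which is the γ-carbon (vinylogous α-position) of the C12 butenolide and carries C8=C9 next to the C10 carbinol. This array is the retron of a Grob-type (retro-vinylogous-aldol/E1cB) fragmentation of a 6/6 bicycle with a leaving group on C9.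
3. The bicycle is cut at C8–C9 and C3–C8 (two vinylogous aldols of the butenolide CH2), the chain at C2–C3 (alkyllithium + γ-lactone), and the butenolide at C7=C11 (HWE) and O–C8.
4. Forward: butenolide (step 8) → chain (step 9) → ring A by C3–C8 and ring B by C8–C9 (step 13) → C3–C8 cleaved again, so the ten-membered ring appears last (step 14) → C13 acetate.
5. Stereochemistry: C6 from (R)-5-oxotetrahydrofuran-2-carboxylic acid; C4 by trans-methylation under C6 control; C10 from (R)-citramalic acid. C3, C8 and C9 of the bicycle are temporary. (Z)-C8=C9 follows from the anti C7/C10 arrangement in the cis-fused bicycle.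

Key step: step 14

Remark: the target is handled as the open 10-hydroxy-3-ketone as drawn; its ring-chain tautomer (C3/C10 hemiketal) is the same compound and may be present in equilibrium.

**Route**

Step 1
Reactants: 1 (R)-citramalic acid
Product: 2 (2R)-2-methylbutane-1,2,4-triol
Conditions: BH3·SMe2 (4 equiv), B(OMe)3, THF, 0 °C → rt; MeOH quench
Reagents that add atoms: none
Why: Borane reduction of carboxylic acids (the malic acid → butanetriol protocol) reduces both CO2H groups and cannot touch the tertiary carbinol centre, which becomes C10.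

Step 2
Reactants: 2 (2R)-2-methylbutane-1,2,4-triol
Product: 3 2-[(4R)-2,2,4-trimethyl-1,3-dioxolan-4-yl]ethan-1-ol
Conditions: Me2C(OMe)2, acetone, TsOH·H2O (cat.), rt; Et3N quench
Reagents that add atoms: 2,2-dimethoxypropane COC(C)(C)OC
Why: Acid-catalysed acetalisation under thermodynamic control favours the five-membered dioxolane over the six-membered dioxane, so the tertiary OH (future C10–OH) and the C9 oxygen are masked together and only the primary OH on the C2 side stays free.

Step 3
Reactants: 3 2-[(4R)-2,2,4-trimethyl-1,3-dioxolan-4-yl]ethan-1-ol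
Product: 4 (4R)-4-(2-iodoethyl)-2,2,4-trimethyl-1,3-dioxolane
Conditions: PPh3, I2, imidazole, CH2Cl2, 0 °C → rt
Reagents that add atoms: iodine II
Why: Appel-type iodination of a primary alcohol, buffered by imidazole so that the acetonide survives; no stereocentre is involved.

Step 4
Reactants: 5 ethyl 2-(diethoxyphosphoryl)acrylate; 6 4-methoxybenzyl alcohol
Product: 7 ethyl 2-(diethoxyphosphoryl)-3-[(4-methoxybenzyl)oxy]propanoate (racemic)
Conditions: KOtBu (5 mol %), THF, 0 °C
Reagents that add atoms: none
Why: Base-catalysed oxa-Michael addition to a doubly activated vinylphosphonate; the new α-centre is racemic and is destroyed in step 8.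

Step 5
Reactants: 7 ethyl 2-(diethoxyphosphoryl)-3-[(4-methoxybenzyl)oxy]propanoate
Product: 8 2-(diethoxyphosphoryl)-3-[(4-methoxybenzyl)oxy]propanoic acid (racemic)
Conditions: LiOH·H2O (1.1 equiv), THF/H2O, 0 °C; 1 M HCl to pH 2
Reagents that add atoms: lithium hydroxide [Li+].[OH-]
Why: Saponification of the carboxylic ester is much faster than P–OEt cleavage, and the carboxylate formed suppresses α-deprotonation and hence retro-Michael loss of the PMB alcohol.

Step 6
Reactants: 9 (2R)-5-oxotetrahydrofuran-2-carboxylic acid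
Product: 10 (2R,4S)-4-methyl-5-oxotetrahydrofuran-2-carboxylic acid
Conditions: LDA (2.2 equiv), THF/DMPU, −78 °C; MeI (1.2 equiv), −78 → −40 °C; 1 M HCl
Reagents that add atoms: iodomethane CI
Why: Dianion alkylation: the carboxylate formed first protects C6–H from deprotonation, the second equivalent of LDA makes the lactone enolate at C4, and MeI should enter anti to the C6 carboxylate to give the trans (4S) lactone (1,3-induction in a γ-lactone enolate).

Step 7
Reactants: 10 (2R,4S)-4-methyl-5-oxotetrahydrofuran-2-carboxylic acid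
Product: 12 (3S,5R)-5-(diazoacetyl)-3-methyldihydrofuran-2(3H)-one, via acid chloride 11 (not isolated)
Conditions: (COCl)2, DMF (cat.), CH2Cl2, 0 °C → rt, evaporate; CH2N2 (3 equiv, ethereal solution), Et2O, 0 °C
Reagents that add atoms: diazomethane C=[N+]=[N-]
Why: Acylation of diazomethane by the acid chloride (first stage of an Arndt–Eistert sequence); it is base-free, so the oxygen-bearing centre C6 is not enolised and no new stereocentre arises.

Step 8
Reactants: 12 (3S,5R)-5-(diazoacetyl)-3-methyldihydrofuran-2(3H)-one; 8 2-(diethoxyphosphoryl)-3-[(4-methoxybenzyl)oxy]propanoic acid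
Product: 14 (3S,5R)-5-{4-[(4-methoxybenzyl)oxymethyl]-5-oxo-2,5-dihydrofuran-3-yl}-3-methyldihydrofuran-2(3H)-one (bis-lactone), via keto phosphonate 13 (not isolated)
Conditions: Rh2(OAc)4 (1 mol %), CH2Cl2, rt; then LiCl, iPr2NEt, MeCN, 0 °C → rt
Reagents that add atoms: none
Why: Rh(II)-catalysed O–H insertion of the diazoketone into the carboxylic acid gives the α-acyloxy ketone, and the phosphonate anion then closes the butenolide by intramolecular Horner–Wadsworth–Emmons reaction (mild LiCl/amine conditions) on the C7 ketone, which installs C11, C12 and C13 at once.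

Step 9
Reactants: 14 bis-lactone; 4 (4R)-4-(2-iodoethyl)-2,2,4-trimethyl-1,3-dioxolane
Product: 17 4-[(1R,3S)-1-hydroxy-3-methyl-4-oxo-6-[(4R)-2,2,4-trimethyl-1,3-dioxolan-4-yl]hexyl]-3-[(4-methoxybenzyl)oxymethyl]furan-2(5H)-one, via alkyllithium 15 (not isolated), via lithium furanolate 16 (not isolated)
Conditions: 4, t-BuLi (2.1 equiv), Et2O, −78 °C; separately 14, LiHMDS (1.05 equiv), THF, −78 °C; 15 (1.2 equiv) cannulated into 16, −78 °C; AcOH, −78 °C
Reagents that add atoms: none
Why: The butenolide is masked in situ as its aromatic lithium 2-oxidofuran (C8–H is the most acidic site), so the primary alkyllithium should add once to the only remaining electrophile, the saturated γ-lactone carbonyl C3, whose tetrahedral adduct survives at −78 °C and gives the γ-hydroxy ketone on protonation (lactone → ketone addition); C4, C6 and C10 are not touched.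

Step 10
Reactants: 17 γ-hydroxy ketone
Product: 18 (1R,3S)-1-{4-[(4-methoxybenzyl)oxymethyl]-5-oxo-2,5-dihydrofuran-3-yl}-3-methyl-4-oxo-6-[(4R)-2,2,4-trimethyl-1,3-dioxolan-4-yl]hexyl 3-methylbut-2-enoate
Conditions: 3-methylbut-2-enoic acid, DCC, DMAP (cat.), CH2Cl2, 0 °C → rt
Reagents that add atoms: 3-methylbut-2-enoic acid CC(C)=CC(=O)O
Why: Steglich esterification of the only secondary hydroxyl (17 reacts through its open hydroxy-ketone form); the carbodiimide method avoids the vinylketene pathway by which senecioyl chloride deconjugates.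

Step 11
Reactants: 18 acetonide senecioate
Product: 19 (1R,3S,7R)-7,8-dihydroxy-1-{4-[(4-methoxybenzyl)oxymethyl]-5-oxo-2,5-dihydrofuran-3-yl}-3,7-dimethyl-4-oxooctyl 3-methylbut-2-enoate
Conditions: AcOH/H2O/THF (3:1:1), 40 °C
Reagents that add atoms: none
Why: Mild acid hydrolysis of the isopropylidene acetal; the esters, the PMB ether and the butenolide are stable to aqueous acetic acid.

Step 12
Reactants: 19 diol
Product: 20 (1R,3S,7R)-7-hydroxy-1-{4-[(4-methoxybenzyl)oxymethyl]-5-oxo-2,5-dihydrofuran-3-yl}-3,7-dimethyl-4,8-dioxooctyl 3-methylbut-2-enoate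
Conditions: SO3·pyridine, DMSO, iPr2NEt, CH2Cl2, 0 °C
Reagents that add atoms: none
Why: Parikh–Doering oxidation converts the primary alcohol into the non-enolisable α-hydroxy aldehyde (C9); the tertiary C10–OH cannot be oxidised and activated DMSO does not cleave the glycol.

Step 13
Reactants: 20 keto aldehyde
Product: 22 tricyclic triol (C3–C8 and C8–C9 closed; 3-OH; 9-OH; 10-OH; mixture at C3/C8/C9), via mono-aldol 21 (not isolated)
Conditions: DBU (1.0 equiv), THF, 0 °C → rt; pH 7 buffer
Reagents that add atoms: none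
Why: Two direct base-mediated vinylogous aldol reactions of the butenolide γ-carbon C8, first onto the C3 ketone (six-membered ring A, reversible) and then, after renewed γ-deprotonation, onto the C9 aldehyde (six-membered ring B, which can close only from the C3 epimer with the chain equatorial, the other returning by retro-aldol); C3, C8 and C9 form as mixtures, which is harmless because all three are erased in step 14.

Step 14
Reactants: 22 tricyclic triol
Product: 24 (4S,6R,8Z,10R)-10-hydroxy-13-[(4-methoxybenzyl)oxy]-6-[(3-methylbut-2-enoyl)oxy]-3-oxogermacra-7(11),8-dien-12,8-olide, via C9 mesylate 23 (not isolated)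
Conditions: MsCl (1.3 equiv), Et3N, CH2Cl2, −20 °C; then DBU (3 equiv), 0 °C → rt; pH 7 buffer
Reagents that add atoms: none
Why: Proposed new method: MsCl/Et3N sulfonylates the only secondary hydroxyl (C9), then DBU deprotonates C3–OH and the alkoxide cleaves the C3–C8 bond by a retro-vinylogous aldol reaction, which is possible because C8 is the γ-carbon of the C12 butenolide and leaves as an aromatic 2-oxidofuran; this ten-membered furanolate expels the β-mesylate at C9 (E1cB), so C8=C9, the C3 ketone and the free C10 carbinol appear in one operation. The closest known reaction types are the Wharton–Grob fragmentation of decalin 1,3-diol monosulfonates to cyclodecenones and the E1cB dehydration of γ-(1-sulfonyloxyalkyl)butenolides to γ-alkylidene butenolides; what is new is their coupling through a butenolide as the electron sink. The ten-membered ring is not closed end to end but arises by four-atom ring expansion of ring A, through cleavage of the bond shared by the two six-membered rings. No stereocentre is formed: C3, C8 and C9 become sp2, so every diastereomer of 22 should converge on one product; C10 keeps its configuration because its C–O bond is never broken (also if the C10 alkoxide first closes a 9,10-epoxide, an equally good leaving group); and the (Z)-geometry is expected because the planar butenolide holds O–C8 equatorial on ring A and axial on ring B, so that C7 and C10 are anti about C8–C9 in the cis-fused bicycle. The selectivities needed are cleavage of C3–C8 instead of C3–C2 or C3–C4 (only C8 gives a stabilised carbanion) and loss of the C9 mesylate instead of the C13 ether from the furanolate (PMBO− is a far poorer leaving group, which is why the acetate is put on last).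

Step 15
Reactants: 24 PMB ether
Product: 25 (4S,6R,8Z,10R)-10,13-dihydroxy-6-[(3-methylbut-2-enoyl)oxy]-3-oxogermacra-7(11),8-dien-12,8-olide
Conditions: DDQ, CH2Cl2/pH 7 buffer (10:1), 0 °C → rt
Reagents that add atoms: none
Why: Oxidative cleavage of the PMB ether by DDQ; the electron-poor dienyl lactone, the tertiary allylic alcohol and the esters should not be oxidised.

Step 16
Reactants: 25 C13 alcohol
Product: 26 CNP0186726.1
Conditions: Ac2O, pyridine, DMAP (cat.), CH2Cl2, 0 °C
Reagents that add atoms: acetic anhydride CC(=O)OC(C)=O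
Why: Acetylation of the primary allylic alcohol; the tertiary C10–OH is inert under these conditions, so no protecting group is needed.

**Compound list**

1 | (R)-citramalic acid, (2R)-2-hydroxy-2-methylbutanedioic acid | C[C@@](O)(CC(=O)O)C(=O)O | starting material
2 | (2R)-2-methylbutane-1,2,4-triol | C[C@@](O)(CCO)CO | intermediate
3 | 2-[(4R)-2,2,4-trimethyl-1,3-dioxolan-4-yl]ethan-1-ol | C[C@@]1(CCO)COC(C)(C)O1 | intermediate
4 | (4R)-4-(2-iodoethyl)-2,2,4-trimethyl-1,3-dioxolane | C[C@@]1(CCI)COC(C)(C)O1 | intermediate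
5 | ethyl 2-(diethoxyphosphoryl)acrylate | CCOC(=O)C(=C)P(=O)(OCC)OCC | starting material
6 | 4-methoxybenzyl alcohol | COc1ccc(CO)cc1 | starting material
7 | ethyl 2-(diethoxyphosphoryl)-3-[(4-methoxybenzyl)oxy]propanoate (racemic) | CCOC(=O)C(COCc1ccc(OC)cc1)P(=O)(OCC)OCC | intermediate
8 | 2-(diethoxyphosphoryl)-3-[(4-methoxybenzyl)oxy]propanoic acid (racemic) | OC(=O)C(COCc1ccc(OC)cc1)P(=O)(OCC)OCC | intermediate
9 | (2R)-5-oxotetrahydrofuran-2-carboxylic acid | OC(=O)[C@H]1CCC(=O)O1 | starting material
10 | (2R,4S)-4-methyl-5-oxotetrahydrofuran-2-carboxylic acid (trans) | OC(=O)[C@H]1C[C@H](C)C(=O)O1 | intermediate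
11 | (2R,4S)-4-methyl-5-oxotetrahydrofuran-2-carbonyl chloride | ClC(=O)[C@H]1C[C@H](C)C(=O)O1 | intermediate (not isolated)
12 | (3S,5R)-5-(diazoacetyl)-3-methyldihydrofuran-2(3H)-one | [N-]=[N+]=CC(=O)[C@H]1C[C@H](C)C(=O)O1 | intermediate
13 | 2-[(2R,4S)-4-methyl-5-oxotetrahydrofuran-2-yl]-2-oxoethyl 2-(diethoxyphosphoryl)-3-[(4-methoxybenzyl)oxy]propanoate | CCOP(=O)(OCC)C(COCc1ccc(OC)cc1)C(=O)OCC(=O)[C@H]1C[C@H](C)C(=O)O1 | intermediate (not isolated)
14 | (3S,5R)-5-{4-[(4-methoxybenzyl)oxymethyl]-5-oxo-2,5-dihydrofuran-3-yl}-3-methyldihydrofuran-2(3H)-one (bis-lactone) | O=C1OCC([C@H]2C[C@H](C)C(=O)O2)=C1COCc3ccc(OC)cc3 | intermediate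
15 | {2-[(4R)-2,2,4-trimethyl-1,3-dioxolan-4-yl]ethyl}lithium | [Li]CC[C@]1(C)COC(C)(C)O1 | intermediate (not isolated)
16 | lithium 2-oxidofuran (γ-deprotonated butenolide) of 14 | [Li+].[O-]C1=C(COCc2ccc(OC)cc2)C(=CO1)[C@H]3C[C@H](C)C(=O)O3 | intermediate (not isolated)
17 | 4-[(1R,3S)-1-hydroxy-3-methyl-4-oxo-6-[(4R)-2,2,4-trimethyl-1,3-dioxolan-4-yl]hexyl]-3-[(4-methoxybenzyl)oxymethyl]furan-2(5H)-one | O=C1OCC([C@H](O)C[C@H](C)C(=O)CC[C@]2(C)COC(C)(C)O2)=C1COCc3ccc(OC)cc3 | intermediate
18 | (1R,3S)-1-{4-[(4-methoxybenzyl)oxymethyl]-5-oxo-2,5-dihydrofuran-3-yl}-3-methyl-4-oxo-6-[(4R)-2,2,4-trimethyl-1,3-dioxolan-4-yl]hexyl 3-methylbut-2-enoate | O=C1OCC([C@H](OC(=O)C=C(C)C)C[C@H](C)C(=O)CC[C@]2(C)COC(C)(C)O2)=C1COCc3ccc(OC)cc3 | intermediate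
19 | (1R,3S,7R)-7,8-dihydroxy-1-{4-[(4-methoxybenzyl)oxymethyl]-5-oxo-2,5-dihydrofuran-3-yl}-3,7-dimethyl-4-oxooctyl 3-methylbut-2-enoate | O=C1OCC([C@H](OC(=O)C=C(C)C)C[C@H](C)C(=O)CC[C@@](C)(O)CO)=C1COCc2ccc(OC)cc2 | intermediate
20 | (1R,3S,7R)-7-hydroxy-1-{4-[(4-methoxybenzyl)oxymethyl]-5-oxo-2,5-dihydrofuran-3-yl}-3,7-dimethyl-4,8-dioxooctyl 3-methylbut-2-enoate | O=C1OCC([C@H](OC(=O)C=C(C)C)C[C@H](C)C(=O)CC[C@@](C)(O)C=O)=C1COCc2ccc(OC)cc2 | intermediate
21 | ring-A mono-aldol: (4R,6S)-7-hydroxy-7-[(3R)-3-hydroxy-3-methyl-4-oxobutyl]-3-{[(4-methoxybenzyl)oxy]methyl}-6-methyl-2-oxo-2,4,5,6,7,7a-hexahydro-1-benzofuran-4-yl 3-methylbut-2-enoate (mixture at C7 and C7a, i.e. C3 and C8) | O=C1OC2C(O)(CC[C@@](C)(O)C=O)[C@@H](C)C[C@@H](OC(=O)C=C(C)C)C2=C1COCc3ccc(OC)cc3 | intermediate (not isolated)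
22 | tricyclic triol: (4S,6R,10R)-3,9,10-trihydroxy-13-[(4-methoxybenzyl)oxy]-6-[(3-methylbut-2-enoyl)oxy]-3,8-cyclogermacr-7(11)-en-12,8-olide (cis-fused 6/6 bicycle on the butenolide; mixture at C3, C8, C9) | O=C1OC23C(O)[C@](C)(O)CCC2(O)[C@@H](C)C[C@@H](OC(=O)C=C(C)C)C3=C1COCc4ccc(OC)cc4 | intermediate
23 | 9-O-methanesulfonate of 22 | O=C1OC23C(OS(C)(=O)=O)[C@](C)(O)CCC2(O)[C@@H](C)C[C@@H](OC(=O)C=C(C)C)C3=C1COCc4ccc(OC)cc4 | intermediate (not isolated)
24 | (4S,6R,8Z,10R)-10-hydroxy-13-[(4-methoxybenzyl)oxy]-6-[(3-methylbut-2-enoyl)oxy]-3-oxogermacra-7(11),8-dien-12,8-olide | COc1ccc(COCC2=C3/C(=C/[C@](C)(O)CCC(=O)[C@@H](C)C[C@H]3OC(=O)C=C(C)C)OC2=O)cc1 | intermediate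
25 | (4S,6R,8Z,10R)-10,13-dihydroxy-6-[(3-methylbut-2-enoyl)oxy]-3-oxogermacra-7(11),8-dien-12,8-olide | OCC1=C2/C(=C/[C@](C)(O)CCC(=O)[C@@H](C)C[C@H]2OC(=O)C=C(C)C)OC1=O | intermediate
26 | CNP0186726.1, (4S,6R,8Z,10R)-13-acetoxy-10-hydroxy-6-[(3-methylbut-2-enoyl)oxy]-3-oxogermacra-7(11),8-dien-12,8-olide | CC(=O)OCC1=C2/C(=C/[C@](C)(O)CCC(=O)[C@@H](C)C[C@H]2OC(=O)C=C(C)C)OC1=O | target

**Step count and risks**

Total step count: 16. Longest linear sequence: 11 steps (steps 1–3 and 9–16, or steps 6–16).

Steps most likely to fail: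

1. Step 14 (proposed new method). The C3 alkoxide may not fragment: the C10 alkoxide could close the 9,10-epoxide and the sequence could stall there, or the released ketone could epimerise at C4 under DBU before the elimination is complete. The fallback closes the ten-membered ring directly, without the C3–C8 template, by known reaction types. It sets out from 20. TIPSOTf/Et3N (CH2Cl2, −78 °C) converts the butenolide into the 2-(triisopropylsilyloxy)furan F1. An intramolecular vinylogous Mukaiyama aldol addition to the aldehyde (BF3·OEt2, CH2Cl2, −78 °C, high dilution; the aldehyde is activated in preference to the ketone) should give the ten-membered γ-(1-hydroxyalkyl)butenolide F2. Mesylation gives the mesylate F3, and DBU effects the usual E1cB elimination of a γ-(1-mesyloxyalkyl)butenolide to the (Z)-alkylidene butenolide. The fallback comes back to the route at 24.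

2. Step 13. The second aldol builds a quaternary carbon between two fully substituted centres, so retro-aldol may dominate and the equilibrium may stop at the mono-aldol stage, or the aldehyde may be consumed by other base-mediated processes. The fallback makes the C8–C9 bond under kinetic, irreversible Lewis-acid conditions. It sets out from 20. Brief treatment with catalytic DBU gives mono-aldol 21, which is isolated here. TESOTf/Et3N converts it into the tris-silyl 2-silyloxyfuran F4. BF3·OEt2 at −78 °C triggers the intramolecular vinylogous Mukaiyama aldol addition to the aldehyde (six-membered ring) to give the bis-silyl ether F5. HF·pyridine removes the two silyl ethers. The fallback comes back to the route at 22.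

3. Step 9. The lithium furanolate may attack the lactone carbonyl within the molecule (Dieckmann-type closure) before the alkyllithium arrives, or the alkyllithium may act as a base at C4 or add twice. The fallback is a Fukuyama ketone synthesis, which tolerates the free butenolide. It sets out from 14 and 4. Me2AlSEt (from Me3Al and EtSH, CH2Cl2, 0 °C) opens the saturated lactone, and the aluminium alkoxide is acylated in the same flask with 3-methylbut-2-enoic anhydride/DMAP to give the thioester senecioate F6. Zinc insertion into 4 (Zn dust, LiCl, THF) gives the alkylzinc iodide F7. Pd-catalysed coupling of F6 with F7 (PdCl2(PPh3)2, toluene/THF) gives the ketone. The fallback comes back to the route at 18.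

**Further compounds**

F1 | step 14 | 2-(triisopropylsilyloxy)furan derived from 20 | CC(C)[Si](OC1=C(COCc2ccc(OC)cc2)C([C@H](OC(=O)C=C(C)C)C[C@H](C)C(=O)CC[C@@](C)(O)C=O)=CO1)(C(C)C)C(C)C
F2 | step 14 | (4S,6R,10R)-9,10-dihydroxy-13-[(4-methoxybenzyl)oxy]-6-[(3-methylbut-2-enoyl)oxy]-3-oxogermacr-7(11)-en-12,8-olide (mixture at C8, C9) | COc1ccc(COCC2=C3C(C(O)[C@](C)(O)CCC(=O)[C@@H](C)C[C@H]3OC(=O)C=C(C)C)OC2=O)cc1
F3 | step 14 | 9-O-methanesulfonate of F2 | COc1ccc(COCC2=C3C(C(OS(C)(=O)=O)[C@](C)(O)CCC(=O)[C@@H](C)C[C@H]3OC(=O)C=C(C)C)OC2=O)cc1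
F4 | step 13 | tris(triethylsilyl) derivative of 21 (2-silyloxyfuran, 3-OTES, 10-OTES) | CC[Si](CC)(CC)OC1=C(COCc2ccc(OC)cc2)C3=C(O1)C(O[Si](CC)(CC)CC)(CC[C@@](C)(O[Si](CC)(CC)CC)C=O)[C@@H](C)C[C@H]3OC(=O)C=C(C)C
F5 | step 13 | 3,10-bis(triethylsilyl) ether of 22 | O=C1OC23C(O)[C@](C)(O[Si](CC)(CC)CC)CCC2(O[Si](CC)(CC)CC)[C@@H](C)C[C@@H](OC(=O)C=C(C)C)C3=C1COCc4ccc(OC)cc4
F6 | step 9 | S-ethyl (2S,4R)-4-{4-[(4-methoxybenzyl)oxymethyl]-5-oxo-2,5-dihydrofuran-3-yl}-2-methyl-4-[(3-methylbut-2-enoyl)oxy]butanethioate | O=C1OCC([C@H](OC(=O)C=C(C)C)C[C@H](C)C(=O)SCC)=C1COCc2ccc(OC)cc2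
F7 | step 9 | {2-[(4R)-2,2,4-trimethyl-1,3-dioxolan-4-yl]ethyl}zinc iodide | I[Zn]CC[C@]1(C)COC(C)(C)O1
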